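The birch flask gains product more slowly over its last interval than over its second. Does a plain second-order law account for that? Birch is the asked flask, followed so far.

- birch: electrophile 0.40 M; nucleophile 1.05 equiv; free base 1.5 equiv; the very flask that is asked about, followed so far
- flask: electrophile 0.40 M; nucleophile 1.05 equiv; free base 1.50 equiv; time 2.5 h

birch run (percent of the electrophile charged): time / min: product / % = 4.00: 6.4; 12.0: 16.6; 20.0: 24.8; 30.0: 33.1; 50.0: 43.6

(readings scatter by 0.3 percentage points)

- at 2.5 h, what has stopped the reaction, if anything has (it is still moving / the nucleophile has run out first / the free base has run out first / all of the electrophile has reacted)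
- the product standing at 2.5 h, as a percentage of the electrophile charged

- the reaction counts as stopped when no species that holds the electrophile changes by six tenths of a point or more over the second half of the time

*Which concentrations set the order?* I take the rate as c(electrophile) times c(nucleophile). The charges stand at 1.05 equiv of nucleophile to the electrophile, the limiting reagent, so the two should fall together. Then product divided by electrophile left, divided again by time, should hold constant. Call this the running constant κ.

*Does it hold?* No. Birch reads 0.0166 min⁻¹ at 12.0 min and 0.0155 min⁻¹ at 50.0 min.

*Is that scatter?* The early κ predicts 45.3% at 50.0 min, and the reading is 43.6%. That gap of 1.7 percentage points stands against a scatter of 0.3 points, though the early κ is itself a reading, so the fall is rough.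

*What do you carry forward?* The share of the early κ lost per minute between those readings, the drift of κ, 0.00179 min⁻¹. Run straight on from 12.0 min, it gives κ = 0.0125 min⁻¹ at 2.5 h, so product 65.2%, good to a few points.

*Has it stopped by then?* The same line gives κ = 0.0147 min⁻¹ and product 52.5% at half the time, so the second half gains 13 points, far above 0.6 of a point. I say it is still moving.

The forecast gave it is still moving and 66%, reasoning that “Product should still be gaining well over 0.6 points across 75–150 min”.

The flask at 2.5 h gives 65.2%: it is still moving. There it holds 0.0710 M of free nucleophile beside 0.0881 M of protonated nucleophile, so c(nucleophile) stands below c(electrophile), 0.139 M. The result puts κ at 0.0125 min⁻¹, beside the 0.0125 min⁻¹ from my line.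

    electrophile + nucleophile → acid set free + product (k = 0.0410 L mol⁻¹ min⁻¹)
    nucleophile + acid set free ⇌ protonated nucleophile, settled at all times (K = 460 L mol⁻¹)
    acid set free + free base ⇌ salt of the base, settled at all times (K = 1400 L mol⁻¹)
    2 free base → homo dimer (k = 0.0360 L mol⁻¹ min⁻¹)

For a neighbour flask, the same charges left until 1.0 h, the drift of 0.00179 min⁻¹ gives κ = 0.0152 min⁻¹, so product 47.7%. The computed flask gives 47.9%.

The readings come from a simulation with made-up constants; noise was put on by code.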